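**Retrosynthetic overview**
- 4'-O-Methyldiplacol comes from a thermal aromatic Claisen [3,3] rearrangement of its 7-O-linalyl ether. That step forms the C6–CH2 bond, and the allylic transposition turns the tertiary linalyl group into the primary (E)-geranyl group.
- The linalyl ether comes from Lindlar reduction of a tertiary propargyl ether, which comes from Cu-mediated O-alkylation of the 7-OH with the dehydrolinalool-derived chloride. The 4'-OMe is installed by selective methylation.
- No ring is built. All three rings and both stereocenters (2R,3R) are inherited from commercial (+)-taxifolin and are never touched.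

Assumptions (reagents are not numbered; only substrates, intermediates and the target are):
- The 7-OH (most acidic) alkylates selectively with 1 equiv of electrophile.
- 4'-OH is methylated in preference to 3'-OH, and the regioisomer is separable.
- In the Claisen, the chelated 5-OH steers rearrangement to C6 over C8.
- The E/Z ratio in the Claisen is modest, and the E isomer is separable.

---

**Step 1**
Reactants: 1, dehydrolinalool (3,7-dimethyloct-6-en-1-yn-3-ol)
Product: 2, 3-chloro-3,7-dimethyloct-6-en-1-yne (racemic)
Conditions: conc. HCl, CaCl2, CuCl (cat.), 0 °C, 1 h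
Reagents that add atoms: hydrogen chloride, Cl
Why: Cu-assisted SN1-type chlorination of a tertiary propargylic alcohol gives the propargyl chloride; the new tertiary stereocenter is racemic and is destroyed in Step 5.

**Step 2**
Reactants: 2, chloride; 3, (2R,3R)-taxifolin
Product: 4, 7-O-(3,7-dimethyloct-6-en-1-yn-3-yl)taxifolin (1:1 mixture of side-chain epimers)
Conditions: DBU (1.1 equiv), CuI (10 mol %), MeCN, 0 °C → rt, Ar
Reagents that add atoms: none (chloride 2 is the reactant)
Why: Cu-allenylidene propargylic etherification (Godfrey-type) is selective for the most acidic phenol, the 7-OH (the 5-OH is chelated and the 3-OH is aliphatic). The mild, short, 0 °C conditions preserve the C2/C3 configuration.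

**Step 3**
Reactants: 4
Product: 5, 4'-O-methyl-7-O-(dehydrolinalyl)taxifolin
Conditions: MeI (1.1 equiv), K2CO3 (1.1 equiv), acetone, rt, 3 h
Reagents that add atoms: iodomethane, CI
Why: Williamson O-methylation of the more acidic B-ring phenol (4'-OH) leaves the 3'-OH, the chelated 5-OH and the 3-OH free; the stereocenters are not involved.

**Step 4**
Reactants: 5
Product: 6, 4'-O-methyl-7-O-linalyl-taxifolin, i.e. the 3,7-dimethylocta-1,6-dien-3-yl ether
Conditions: H2 (1 atm), Lindlar catalyst, quinoline, EtOAc, rt
Reagents that add atoms: none (H2 adds only hydrogen)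
Why: Lindlar semi-hydrogenation reduces the terminal alkyne to the vinyl group and leaves the trisubstituted alkene, the aryl ketone and the phenols untouched.

**Step 5**
Reactants: 6
Product: 7, 4'-O-methyldiplacol (target)
Conditions: o-dichlorobenzene, BHT, sealed tube, 150–160 °C, 4–6 h (neutral, degassed); then AgNO3-silica chromatography
Reagents that add atoms: none
Why: The aromatic Claisen [3,3] rearrangement of the aryl linalyl ether bonds the vinyl CH2 terminus to C6 and forms the trisubstituted alkene. The chair transition state with the larger chain pseudo-equatorial gives the (E)-geranyl group, and the neutral medium avoids retro-oxa-Michael epimerization of C2/C3. The dienone intermediate tautomerizes to the 5,7-dihydroxy arene, and the C2 and C3 centers are untouched.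

---

**Compound list**

| No. | Name | SMILES | Role |
|---|---|---|---|
| 1 | Dehydrolinalool | C#CC(C)(O)CCC=C(C)C | starting material |
| 2 | 3-Chloro-3,7-dimethyloct-6-en-1-yne | C#CC(C)(Cl)CCC=C(C)C | intermediate |
| 3 | (2R,3R)-Taxifolin | Oc1ccc([C@H]2Oc3cc(O)cc(O)c3C(=O)[C@@H]2O)cc1O | starting material |
| 4 | 7-O-(3,7-Dimethyloct-6-en-1-yn-3-yl)taxifolin | Oc1ccc([C@H]2Oc3cc(OC(C)(C#C)CCC=C(C)C)cc(O)c3C(=O)[C@@H]2O)cc1O | intermediate |
| 5 | 4'-O-Methyl-7-O-(dehydrolinalyl)taxifolin | COc1ccc([C@H]2Oc3cc(OC(C)(C#C)CCC=C(C)C)cc(O)c3C(=O)[C@@H]2O)cc1O | intermediate |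
| 6 | 4'-O-Methyl-7-O-linalyl-taxifolin | COc1ccc([C@H]2Oc3cc(OC(C)(C=C)CCC=C(C)C)cc(O)c3C(=O)[C@@H]2O)cc1O | intermediate |
| 7 | 4'-O-Methyldiplacol | COc1ccc([C@H]2Oc3cc(O)c(C/C=C(\C)CCC=C(C)C)c(O)c3C(=O)[C@@H]2O)cc1O | target |

**Totals:** 5 steps in total. The longest linear sequence is 5 steps (1 → 2 → 4 → 5 → 6 → 7).

**Three steps most likely to fail**
1. **Step 5 (Claisen).** It may give C6/C8 mixtures and a roughly 1:1 geranyl/neryl ratio, and the dihydroflavonol may partly epimerize or ring-open on heating.
   - Fallback: block C8 by bromination of 4, run the Claisen with C6 as the only ortho position, then remove the bromine by Pd transfer hydrogenolysis. For the geometry problem, replace the sigmatropic step with direct C6 geranylation of a 7-O-protected substrate using (E)-geranyl bromide.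
2. **Step 2 (7-O tertiary propargylation).** The free catechol can be oxidized or alkylated under Cu/DBU.
   - Fallback: protect the 7-OH as its allyl ether first, methylate 4'-OH, remove the allyl group with Pd(0)/morpholine, and then propargylate the 7-OH.
3. **Step 3 (4'- vs 3'-O-methylation).** Selectivity is only modest.
   - Fallback: start from (S)-hesperetin, which already carries 3'-OH/4'-OMe, and install the trans 3-OH by substrate-controlled enolate hydroxylation.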